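**Plan**

- Retrosynthetic cuts: first the three aryl O–CH2OMe bonds (protecting groups), then both aryl–vinyl bonds of the stilbene, C4(ring A)–CH= and =CH–C1(ring B), and last the C2(ring A)–CH2 bond to the geranyl chain.
- Enabling feature: the trans CH=CH bridge is a bare two-carbon unit whose two sp2 carbons each carry one aryl carbon (C4 of the 2-geranylphenol ring A, C1 of the 3,5-dioxygenated ring B). One vinylboron reagent can therefore act as Heck acceptor for a ring A iodide and then as Suzuki donor toward a ring B bromide.
- Forward order: ortho C-geranylation of 4-iodophenol and MOM protection (ring A piece); bis-MOM protection of 5-bromoresorcinol (ring B piece); one-flask Heck–Suzuki union of ring A, the two-carbon bridge and ring B; acidic methanolysis. Both benzene rings are purchased and no ring is formed.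
- Stereochemistry: there is no stereocentre. The 2E side-chain alkene is carried unchanged from geranyl bromide. The E stilbene alkene comes from syn carbopalladation and syn β-hydride elimination, followed by a stereoretentive Suzuki stage.

Key step: step 4

Remark: 4-iodophenol, geranyl bromide, 5-bromoresorcinol and vinylboronic acid pinacol ester are taken as purchasable; stilbene-containing compounds should be handled in subdued light to avoid E/Z photoisomerisation.

**Route**

Step 1
Reactants: 1 4-iodophenol; 2 geranyl bromide [(2E)-1-bromo-3,7-dimethylocta-2,6-diene]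
Product: 4 2-[(2E)-3,7-dimethylocta-2,6-dien-1-yl]-4-iodophenol (2-geranyl-4-iodophenol), via sodium 4-iodophenoxide 3 (not isolated)
Conditions: 1 (1.3 equiv), NaH (1.3 equiv), toluene, 0 °C → rt; then 2 (1.0 equiv), rt, dark
Reagents that add atoms: none
Why: In toluene the sodium phenoxide is a tight, aggregated ion pair whose oxygen is shielded by sodium, so the allylic bromide should be attacked in SN2 fashion by the ortho carbon (ortho C-alkylation of a phenoxide in a non-polar medium); the para position is blocked by iodine, the dienone tautomerises to the phenol, and the 2E geometry is retained.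

Step 2
Reactants: 4 2-geranyl-4-iodophenol
Product: 5 2-[(2E)-3,7-dimethylocta-2,6-dien-1-yl]-4-iodo-1-(methoxymethoxy)benzene
Conditions: MOMCl, i-Pr2NEt, CH2Cl2, 0 °C → rt
Reagents that add atoms: chloromethyl methyl ether (MOMCl), COCCl
Why: O-Alkylation of the phenol by the highly reactive α-chloro ether (MOM protection, Williamson-type) should proceed cleanly under amine base, which touches neither the aryl iodide nor the alkenes.

Step 3
Reactants: 6 5-bromoresorcinol (5-bromobenzene-1,3-diol)
Product: 7 1-bromo-3,5-bis(methoxymethoxy)benzene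
Conditions: MOMCl (2.5 equiv), i-Pr2NEt (3 equiv), CH2Cl2, 0 °C → rt
Reagents that add atoms: chloromethyl methyl ether (MOMCl), COCCl
Why: Double MOM protection of the two equivalent phenols (Williamson-type O-alkylation) is routine and leaves the aryl bromide untouched.

Step 4
Reactants: 5 2-geranyl-4-iodo-1-(methoxymethoxy)benzene; 8 vinylboronic acid pinacol ester (4,4,5,5-tetramethyl-2-vinyl-1,3,2-dioxaborolane); 7 1-bromo-3,5-bis(methoxymethoxy)benzene
Product: 10 1-[(E)-2-{3-[(2E)-3,7-dimethylocta-2,6-dien-1-yl]-4-(methoxymethoxy)phenyl}ethenyl]-3,5-bis(methoxymethoxy)benzene (tris-MOM schweinfurthin I), via (E)-2-arylvinylboronic pinacol ester 9 (not isolated)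
Conditions: 5 (1.0 equiv), 8 (1.1 equiv), Pd[P(t-Bu)3]2 (5 mol %), i-Pr2NH (2 equiv), dry toluene, 80 °C; then 7 (1.2 equiv), 3 M aq. K3PO4 (3 equiv), 80 °C, same flask
Reagents that add atoms: none
Why: Oxidative addition of the C–I bond of 5 to the zerovalent palladium–P(t-Bu)3 complex, syn carbopalladation of 8 with the aryl group delivered to the unsubstituted CH2 carbon, and syn β-hydride elimination should give the (E)-2-arylvinylboronate 9, while i-Pr2NH takes up HI and returns zerovalent palladium. The closest known reaction type is the boron-retentive Mizoroki–Heck arylation of vinylboronic pinacol esters run in one flask with a Suzuki–Miyaura coupling to give unsymmetrical (E)-stilbenes. No ring is closed and no stereocentre is created; the only stereo-element made is the E alkene, fixed by the syn-addition/syn-elimination sequence of the Heck stage and carried over by the stereoretentive transmetalation and reductive elimination of the Suzuki stage. The step needs Heck rather than Suzuki reactivity at the C–B bond in the first stage, which the dry amine base secures because no boronate "ate" complex forms without hydroxide or phosphate; adding aqueous K3PO4 together with 7 then switches transmetalation on. Single arylation is secured by the small excess of 8 and the lower reactivity of the β-arylated alkene 9 toward a second insertion, and cross-selectivity between the two halides by the iodide being used up before the bromide enters the flask. The trisubstituted geranyl alkenes are too hindered to insert, and the MOM ethers are inert to amine and phosphate bases.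

Step 5
Reactants: 10 tris-MOM schweinfurthin I
Product: 11 schweinfurthin I, 5-[(E)-2-{3-[(2E)-3,7-dimethylocta-2,6-dien-1-yl]-4-hydroxyphenyl}ethenyl]benzene-1,3-diol
Conditions: p-TsOH·H2O (cat.), MeOH, rt, dark
Reagents that add atoms: none
Why: Acid-catalysed transacetalisation of the three aryl MOM ethers with methanol (acetal methanolysis) should release the phenols and dimethoxymethane under conditions mild enough to leave the trisubstituted alkenes and the stilbene untouched.

**Compound list**

1 | 4-iodophenol | Oc1ccc(I)cc1 | starting material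
2 | geranyl bromide, (2E)-1-bromo-3,7-dimethylocta-2,6-diene | CC(C)=CCC/C(C)=C/CBr | starting material
3 | sodium 4-iodophenoxide | [Na+].[O-]c1ccc(I)cc1 | intermediate (not isolated)
4 | 2-[(2E)-3,7-dimethylocta-2,6-dien-1-yl]-4-iodophenol | CC(C)=CCC/C(C)=C/Cc1cc(I)ccc1O | intermediate
5 | 2-[(2E)-3,7-dimethylocta-2,6-dien-1-yl]-4-iodo-1-(methoxymethoxy)benzene | CC(C)=CCC/C(C)=C/Cc1cc(I)ccc1OCOC | intermediate
6 | 5-bromoresorcinol | Oc1cc(O)cc(Br)c1 | starting material
7 | 1-bromo-3,5-bis(methoxymethoxy)benzene | COCOc1cc(Br)cc(OCOC)c1 | intermediate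
8 | vinylboronic acid pinacol ester | C=CB1OC(C)(C)C(C)(C)O1 | starting material
9 | 2-[(E)-2-{3-[(2E)-3,7-dimethylocta-2,6-dien-1-yl]-4-(methoxymethoxy)phenyl}ethenyl]-4,4,5,5-tetramethyl-1,3,2-dioxaborolane | CC(C)=CCC/C(C)=C/Cc1cc(/C=C/B2OC(C)(C)C(C)(C)O2)ccc1OCOC | intermediate (not isolated)
10 | 1-[(E)-2-{3-[(2E)-3,7-dimethylocta-2,6-dien-1-yl]-4-(methoxymethoxy)phenyl}ethenyl]-3,5-bis(methoxymethoxy)benzene | CC(C)=CCC/C(C)=C/Cc1cc(/C=C/c2cc(OCOC)cc(OCOC)c2)ccc1OCOC | intermediate
11 | schweinfurthin I | CC(C)=CCC/C(C)=C/Cc1cc(/C=C/c2cc(O)cc(O)c2)ccc1O | target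

**Count**

Total steps: 5. Longest linear sequence: 4 steps (steps 1, 2, 4, 5); step 3 is a one-step side branch.

**Steps most likely to fail, with fallbacks**

Step 4. Possible failure: premature Suzuki-type transfer of the vinyl group during the Heck stage, a second arylation of the styrylboronate, or protodeboronation once aqueous base is present, each of which would erode the three-component union. The fallback sets out from 7 and 8 and comes back to the route at 10. It forms the same two aryl–vinyl bonds in the opposite order and in two flasks, so no boron has to survive a Heck reaction. Suzuki–Miyaura vinylation of bromide 7 with 8 (Pd(PPh3)4, K2CO3, dioxane/H2O, 90 °C) should give 1,3-bis(methoxymethoxy)-5-vinylbenzene F1, which is isolated. A conventional Mizoroki–Heck reaction of this styrene with iodide 5 (Pd(OAc)2, P(o-tol)3, Et3N, DMF, 90 °C) should then give the E stilbene 10.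

Step 1. Possible failure: O-alkylation and double alkylation competing with ortho C-alkylation, or partial SN2′ attack, leaving little of the mono-ortho-geranylated phenol. The fallback sets out from geranyl bromide 2 and comes back to the route at 5; the aryl partner becomes purchased 2,4-dibromophenol (Oc1ccc(Br)cc1Br). MOM protection (MOMCl, i-Pr2NEt, CH2Cl2) should give 2,4-dibromo-1-(methoxymethoxy)benzene F2. Bromine–lithium exchange with n-BuLi in Et2O at −78 °C should occur at the bromine ortho to the chelating MOM ether to give 5-bromo-2-(methoxymethoxy)phenyllithium F3. Copper-mediated SN2 allylation with 2 (CuBr·SMe2, −78 °C → rt) should give 4-bromo-2-[(2E)-3,7-dimethylocta-2,6-dien-1-yl]-1-(methoxymethoxy)benzene F4. A copper-catalysed aromatic Finkelstein exchange (CuI, NaI, trans-N,N′-dimethylcyclohexane-1,2-diamine, dioxane, 110 °C) then converts the aryl bromide into iodide 5.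

Step 5. Possible failure: acid-promoted cyclisation of the freed ortho-geranyl phenol onto its 2,3-alkene (chroman formation) or addition of methanol to the trisubstituted alkenes before all three acetals have been cleaved. The fallback sets out from 4 and 6 (with 8 as before) and comes back to the route at 11; it replaces the acid-labile acetals by fluoride-labile silyl ethers. Silylation (TIPSCl, imidazole, DMF) should give {2-[(2E)-3,7-dimethylocta-2,6-dien-1-yl]-4-iodophenoxy}tri(propan-2-yl)silane F5 from 4 and 1-bromo-3,5-bis[tri(propan-2-yl)silyloxy]benzene F6 from 6. The same one-flask Heck–Suzuki sequence with 8 should pass through the TIPS-protected (E)-styrylboronic pinacol ester F7, not isolated, to tris-TIPS schweinfurthin I F8. Buffered fluoride (TBAF, AcOH, THF, 0 °C) should then release 11 without any acid strong enough to engage the alkenes.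

Further compounds
F1 | step 4 | 1,3-bis(methoxymethoxy)-5-vinylbenzene | C=Cc1cc(OCOC)cc(OCOC)c1
F2 | step 1 | 2,4-dibromo-1-(methoxymethoxy)benzene | COCOc1ccc(Br)cc1Br
F3 | step 1 | 5-bromo-2-(methoxymethoxy)phenyllithium | [Li]c1cc(Br)ccc1OCOC
F4 | step 1 | 4-bromo-2-[(2E)-3,7-dimethylocta-2,6-dien-1-yl]-1-(methoxymethoxy)benzene | CC(C)=CCC/C(C)=C/Cc1cc(Br)ccc1OCOC
F5 | step 5 | {2-[(2E)-3,7-dimethylocta-2,6-dien-1-yl]-4-iodophenoxy}tri(propan-2-yl)silane | CC(C)=CCC/C(C)=C/Cc1cc(I)ccc1O[Si](C(C)C)(C(C)C)C(C)C
F6 | step 5 | 1-bromo-3,5-bis[tri(propan-2-yl)silyloxy]benzene | CC(C)[Si](Oc1cc(Br)cc(O[Si](C(C)C)(C(C)C)C(C)C)c1)(C(C)C)C(C)C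
F7 | step 5 | 2-[(E)-2-{3-[(2E)-3,7-dimethylocta-2,6-dien-1-yl]-4-[tri(propan-2-yl)silyloxy]phenyl}ethenyl]-4,4,5,5-tetramethyl-1,3,2-dioxaborolane | CC(C)=CCC/C(C)=C/Cc1cc(/C=C/B2OC(C)(C)C(C)(C)O2)ccc1O[Si](C(C)C)(C(C)C)C(C)C
F8 | step 5 | tris-TIPS schweinfurthin I, 1-[(E)-2-{3-[(2E)-3,7-dimethylocta-2,6-dien-1-yl]-4-[tri(propan-2-yl)silyloxy]phenyl}ethenyl]-3,5-bis[tri(propan-2-yl)silyloxy]benzene | CC(C)=CCC/C(C)=C/Cc1cc(/C=C/c2cc(O[Si](C(C)C)(C(C)C)C(C)C)cc(O[Si](C(C)C)(C(C)C)C(C)C)c2)ccc1O[Si](C(C)C)(C(C)C)C(C)C
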